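**Retrosynthetic overview**
1. Ring C is opened at O1–C2 (intramolecular Mitsunobu etherification) and at C3–C4 (Evans benzylation of a ring B arylacetyl oxazolidinone with a ring A benzyl bromide, which sets the single (R) centre).
2. Ring A piece: 2,4-dihydroxybenzaldehyde, C-prenylated between its two oxygens. Ring B piece: chromene carbamate 11, extended at C6 by carbamate-directed lithiation.
3. Key disconnection: the dimethylpyran of ring B is cut at both C–C bonds that flank its C3=C4 unit (C4–C4a and C2–C3). It is made in one operation from aryl isopropenyl ether 7 and ethyl vinyl ether by an oxa-Povarov-type [4+2] annulation with ipso-desilylative closure and loss of ethanol.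
4. Enabling feature: chromene C4a is the carbon between the two oxygens of the resorcinol ring B, and C2 is an acetone-level carbon on the pyran oxygen O1, so C4a=C8a–O1–C2(+) is an aryl oxocarbenium 2-oxadiene. A SiMe3 group on C4a, placed from symmetric 2-bromoresorcinol, steers the closure and leaves in it.
5. Order of ring formation: ring B arene (bought), then the pyran of the chromene (step 3), then ring C (step 13); ring A is bought.

Key step: step 3

Remark: the stereocentre is (3R) as drawn; it keeps the descriptor R from step 11 to the target because the priority order (carbon bearing O > ring B > benzylic CH2 > H) does not change.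

**Step 1**
Reactants: 1 2-bromoresorcinol
Product: 5 3-hydroxy-2-(trimethylsilyl)phenyl diethylcarbamate, via bis(trimethylsilyl) ether 2 (not isolated), via lithium silylphenoxide 3 (not isolated), via silyl ether carbamate 4 (not isolated)
Conditions: (Me3Si)2NH, THF, 65 °C, evaporate; n-BuLi, THF, −78 → 0 °C; ClCONEt2, DMPU, −78 → 50 °C; aq. citric acid/MeOH work-up
Reagents that add atoms: hexamethyldisilazane C[Si](C)(C)N[Si](C)(C)C; diethylcarbamoyl chloride CCN(CC)C(Cl)=O
Why: Bis-silylation, bromine–lithium exchange and the retro-Brook 1,3 O-to-C silyl shift (the usual entry to ortho-silyl phenols) should put SiMe3 on the carbon between the two oxygens and leave a single lithium phenoxide, which alone is carbamoylated, so the symmetric diol is desymmetrised without statistics.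

**Step 2**
Reactants: 5 3-hydroxy-2-(trimethylsilyl)phenyl diethylcarbamate; 6 isopropenylboronic acid pinacol ester
Product: 7 3-(prop-1-en-2-yloxy)-2-(trimethylsilyl)phenyl diethylcarbamate
Conditions: Cu(OAc)2 (20 mol %), pyridine, 4 Å molecular sieves, O2 (1 atm), CH2Cl2, 25 °C
Reagents that add atoms: none
Why: Chan–Lam oxidative C–O coupling of a phenol with an alkenylboronate should give the aryl isopropenyl ether at room temperature without acid, which the acid-labile aryl–silicon bond would not tolerate.

**Step 3**
Reactants: 7 3-(prop-1-en-2-yloxy)-2-(trimethylsilyl)phenyl diethylcarbamate; 8 ethyl vinyl ether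
Product: 11 2,2-dimethyl-2H-chromen-5-yl diethylcarbamate, via alpha-chloro ether 9 (not isolated), via 4-ethoxychroman 10 (not isolated)
Conditions: HCl (1.0 equiv, Et2O solution), CH2Cl2, −78 °C; then 8 (1.3 equiv, slow addition), SnCl4 (20 mol %), −78 → 0 °C; then TsOH (10 mol %), 35 °C
Reagents that add atoms: none
Why: Proposed new method: Markovnikov addition of HCl to the enol ether gives the tertiary alpha-chloro ether 9, whose SnCl4-assisted ionisation can only give the aryl oxocarbenium ion (cationic 2-oxadiene C4a=C8a–O1=C2); the beta-carbon of 8 adds to it (C2–C3 bond), the resulting ethoxycarbenium ion at C4 is attacked by the arene at the silicon-bearing carbon (C4–C4a bond, loss of Me3SiCl) to give 10, and acid then eliminates ethanol to the chromene. The closest known reactions are the oxa-Povarov reaction of aryl oxocarbenium ions with alkenes, the Povarov reaction with vinyl ethers followed by loss of the alcohol, and silicon-directed ipso Pictet–Spengler and Friedel–Crafts cyclisations. The pyran ring closes in a formal [4+2] sense, the second bond by a six-membered ipso Friedel–Crafts attack on the exocyclic oxocarbenium carbon (6-exo at the cation). The only stereocentre formed (C4 of 10) is racemic and is erased by the elimination. The step needs closure at the carbon between the two oxygens and not at the free ortho position para to the carbamate; the beta-silicon stabilisation of the ipso Wheland intermediate and relief of strain should secure this, the chloride precursor removes any doubt about which C–O bond ionises, and slow addition of 8 should keep telomerisation of the vinyl ether down.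

**Step 4**
Reactants: 11 2,2-dimethyl-2H-chromen-5-yl diethylcarbamate
Product: 13 6-(2-hydroxyethyl)-2,2-dimethyl-2H-chromen-5-yl diethylcarbamate, via 6-lithio carbamate 12 (not isolated)
Conditions: s-BuLi, TMEDA, THF, −78 °C; then oxirane, BF3·OEt2, −78 °C; then H2O
Reagents that add atoms: oxirane C1CO1
Why: Directed ortho-metalation by the O-carbamate should lithiate the only free ortho position (C6), and BF3-assisted epoxide opening at −78 °C should outrun the anionic ortho-Fries shift.

**Step 5**
Reactants: 13 6-(2-hydroxyethyl)-2,2-dimethyl-2H-chromen-5-yl diethylcarbamate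
Product: 14 2-[5-(diethylcarbamoyloxy)-2,2-dimethyl-2H-chromen-6-yl]acetic acid
Conditions: TEMPO (20 mol %), PhI(OAc)2 (2.2 equiv), MeCN/H2O, 25 °C
Reagents that add atoms: water O
Why: TEMPO/PhI(OAc)2 oxidation in aqueous acetonitrile takes a primary alcohol through the aldehyde hydrate to the acid under near-neutral conditions that should spare the chromene double bond and the carbamate.

**Step 6**
Reactants: 14 2-[5-(diethylcarbamoyloxy)-2,2-dimethyl-2H-chromen-6-yl]acetic acid; 15 (R)-4-benzyloxazolidin-2-one
Product: 17 (R)-4-benzyl-3-{2-[5-(diethylcarbamoyloxy)-2,2-dimethyl-2H-chromen-6-yl]acetyl}oxazolidin-2-one, via mixed pivalic anhydride 16 (not isolated)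
Conditions: t-BuCOCl, Et3N, THF, −20 °C; then 15, LiCl, −20 → 25 °C
Reagents that add atoms: none
Why: N-acylation of the Evans auxiliary through the mixed pivalic anhydride with Et3N/LiCl avoids strong base and acid chlorides, which would ketenise an arylacetic acid.

**Step 7**
Reactants: 18 2,4-dihydroxybenzaldehyde; 19 prenyl bromide
Product: 20 2,4-dihydroxy-3-(3-methylbut-2-en-1-yl)benzaldehyde
Conditions: KOH, H2O, 0 → 25 °C
Reagents that add atoms: none
Why: Nuclear C-alkylation of the resorcinol-type phenoxide in water (solvated oxygen, soft allylic bromide) should place the prenyl group on the doubly activated carbon between the two oxygens, a known direct prenylation for which a modest yield is expected.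

**Step 8**
Reactants: 20 2,4-dihydroxy-3-(3-methylbut-2-en-1-yl)benzaldehyde
Product: 21 4-formyl-2-(3-methylbut-2-en-1-yl)-1,3-phenylene bis(2,2-dimethylpropanoate)
Conditions: t-BuCOCl, Et3N, DMAP (cat.), CH2Cl2, 0 → 40 °C
Reagents that add atoms: pivaloyl chloride CC(C)(C)C(Cl)=O
Why: DMAP-catalysed acylation; the pivalates make the later benzylic bromide less electron-rich and stable, should resist the enolate of step 11 and are removed by hydride in step 12.

**Step 9**
Reactants: 21 4-formyl-2-(3-methylbut-2-en-1-yl)-1,3-phenylene bis(2,2-dimethylpropanoate)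
Product: 22 4-(hydroxymethyl)-2-(3-methylbut-2-en-1-yl)-1,3-phenylene bis(2,2-dimethylpropanoate)
Conditions: NaBH4, CeCl3·7H2O, MeOH/THF, −40 °C; AcOH quench
Reagents that add atoms: none
Why: Luche reduction reduces the aldehyde fast at low temperature in a weakly acidic medium, so the benzylic alkoxide should not pick up the neighbouring pivaloyl group.

**Step 10**
Reactants: 22 4-(hydroxymethyl)-2-(3-methylbut-2-en-1-yl)-1,3-phenylene bis(2,2-dimethylpropanoate)
Product: 23 4-(bromomethyl)-2-(3-methylbut-2-en-1-yl)-1,3-phenylene bis(2,2-dimethylpropanoate)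
Conditions: PPh3, CBr4, CH2Cl2, 0 °C
Reagents that add atoms: tetrabromomethane BrC(Br)(Br)Br
Why: Appel bromination is neutral, so neither the prenyl double bond nor the esters should be touched.

**Step 11**
Reactants: 17 (R)-4-benzyl-3-{2-[5-(diethylcarbamoyloxy)-2,2-dimethyl-2H-chromen-6-yl]acetyl}oxazolidin-2-one; 23 4-(bromomethyl)-2-(3-methylbut-2-en-1-yl)-1,3-phenylene bis(2,2-dimethylpropanoate)
Product: 25 (R)-4-benzyl-3-{(2R)-3-[2,4-bis(pivaloyloxy)-3-(3-methylbut-2-en-1-yl)phenyl]-2-[5-(diethylcarbamoyloxy)-2,2-dimethyl-2H-chromen-6-yl]propanoyl}oxazolidin-2-one, via sodium Z-enolate 24 (not isolated)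
Conditions: NaN(SiMe3)2, THF, −78 °C; then 23, −78 → −30 °C
Reagents that add atoms: none
Why: Evans asymmetric alkylation: the chelated Z sodium enolate should be benzylated on the face opposite the benzyl group of the (R)-auxiliary, which sets the (R) centre (ring B outranks the new benzylic CH2).

**Step 12**
Reactants: 25 the alkylated imide
Product: 26 6-{(2R)-1-[2,4-dihydroxy-3-(3-methylbut-2-en-1-yl)phenyl]-3-hydroxypropan-2-yl}-2,2-dimethyl-2H-chromen-5-yl diethylcarbamate
Conditions: LiBH4, MeOH, THF, 0 → 40 °C
Reagents that add atoms: none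
Why: Reductive removal of the Evans auxiliary with LiBH4 should give the primary alcohol without epimerisation, and the same hydride should cleave the two activated aryl pivalates while the N,N-diethylcarbamate stays.

**Step 13**
Reactants: 26 the triol
Product: 27 6-[(3R)-7-hydroxy-8-(3-methylbut-2-en-1-yl)chroman-3-yl]-2,2-dimethyl-2H-chromen-5-yl diethylcarbamate
Conditions: PPh3, DIAD, THF (0.01 M), 0 → 25 °C
Reagents that add atoms: none
Why: Intramolecular Mitsunobu etherification should close ring C (6-exo-tet) through the only phenol that can reach the activated primary carbon, the ring B oxygen being blocked as carbamate; the stereocentre is not involved.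

**Step 14**
Reactants: 27 the isoflavan carbamate
Product: 28 (3R)-3-(5-hydroxy-2,2-dimethyl-2H-chromen-6-yl)-8-(3-methylbut-2-en-1-yl)chroman-7-ol
Conditions: LiAlH4, THF, 66 °C; H2O, aq. NaOH work-up
Reagents that add atoms: none
Why: LiAlH4 reductively cleaves the hindered aryl N,N-diethylcarbamate to the phenoxide under basic, acid-free conditions that should leave the prenyl group, the chromene and the stereocentre untouched.

**Compound list**
1 | 2-bromoresorcinol | Oc1cccc(O)c1Br | starting material
2 | 2-bromo-1,3-bis(trimethylsilyloxy)benzene (not isolated) | C[Si](C)(C)Oc1cccc(O[Si](C)(C)C)c1Br | intermediate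
3 | lithium 2-(trimethylsilyl)-3-(trimethylsilyloxy)phenolate (not isolated) | [Li+].[O-]c1cccc(O[Si](C)(C)C)c1[Si](C)(C)C | intermediate
4 | 2-(trimethylsilyl)-3-(trimethylsilyloxy)phenyl diethylcarbamate (not isolated) | CCN(CC)C(=O)Oc1cccc(O[Si](C)(C)C)c1[Si](C)(C)C | intermediate
5 | 3-hydroxy-2-(trimethylsilyl)phenyl diethylcarbamate | CCN(CC)C(=O)Oc1cccc(O)c1[Si](C)(C)C | intermediate
6 | isopropenylboronic acid pinacol ester | CC(=C)B1OC(C)(C)C(C)(C)O1 | starting material
7 | 3-(prop-1-en-2-yloxy)-2-(trimethylsilyl)phenyl diethylcarbamate | CCN(CC)C(=O)Oc1cccc(OC(C)=C)c1[Si](C)(C)C | intermediate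
8 | ethyl vinyl ether | C=COCC | starting material
9 | 3-[(2-chloropropan-2-yl)oxy]-2-(trimethylsilyl)phenyl diethylcarbamate (not isolated) | CCN(CC)C(=O)Oc1cccc(OC(C)(C)Cl)c1[Si](C)(C)C | intermediate
10 | 4-ethoxy-2,2-dimethylchroman-5-yl diethylcarbamate (racemic, not isolated) | CCOC1CC(C)(C)Oc2cccc(OC(=O)N(CC)CC)c12 | intermediate
11 | 2,2-dimethyl-2H-chromen-5-yl diethylcarbamate | CCN(CC)C(=O)Oc1cccc2c1C=CC(C)(C)O2 | intermediate
12 | 6-lithio-2,2-dimethyl-2H-chromen-5-yl diethylcarbamate (not isolated) | [Li]c1ccc2c(c1OC(=O)N(CC)CC)C=CC(C)(C)O2 | intermediate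
13 | 6-(2-hydroxyethyl)-2,2-dimethyl-2H-chromen-5-yl diethylcarbamate | OCCc1ccc2c(c1OC(=O)N(CC)CC)C=CC(C)(C)O2 | intermediate
14 | 2-[5-(diethylcarbamoyloxy)-2,2-dimethyl-2H-chromen-6-yl]acetic acid | OC(=O)Cc1ccc2c(c1OC(=O)N(CC)CC)C=CC(C)(C)O2 | intermediate
15 | (R)-4-benzyloxazolidin-2-one | O=C1N[C@H](Cc2ccccc2)CO1 | starting material
16 | mixed anhydride of 14 with pivalic acid (not isolated) | CC(C)(C)C(=O)OC(=O)Cc1ccc2c(c1OC(=O)N(CC)CC)C=CC(C)(C)O2 | intermediate
17 | (R)-4-benzyl-3-{2-[5-(diethylcarbamoyloxy)-2,2-dimethyl-2H-chromen-6-yl]acetyl}oxazolidin-2-one | O=C(Cc1ccc2c(c1OC(=O)N(CC)CC)C=CC(C)(C)O2)N1[C@H](Cc2ccccc2)COC1=O | intermediate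
18 | 2,4-dihydroxybenzaldehyde | O=Cc1ccc(O)cc1O | starting material
19 | prenyl bromide (1-bromo-3-methylbut-2-ene) | CC(C)=CCBr | starting material
20 | 2,4-dihydroxy-3-(3-methylbut-2-en-1-yl)benzaldehyde | O=Cc1ccc(O)c(CC=C(C)C)c1O | intermediate
21 | 4-formyl-2-(3-methylbut-2-en-1-yl)-1,3-phenylene bis(2,2-dimethylpropanoate) | O=Cc1ccc(OC(=O)C(C)(C)C)c(CC=C(C)C)c1OC(=O)C(C)(C)C | intermediate
22 | 4-(hydroxymethyl)-2-(3-methylbut-2-en-1-yl)-1,3-phenylene bis(2,2-dimethylpropanoate) | OCc1ccc(OC(=O)C(C)(C)C)c(CC=C(C)C)c1OC(=O)C(C)(C)C | intermediate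
23 | 4-(bromomethyl)-2-(3-methylbut-2-en-1-yl)-1,3-phenylene bis(2,2-dimethylpropanoate) | BrCc1ccc(OC(=O)C(C)(C)C)c(CC=C(C)C)c1OC(=O)C(C)(C)C | intermediate
24 | sodium Z-enolate of 17 (not isolated) | [Na+].[O-]/C(=C\c1ccc2c(c1OC(=O)N(CC)CC)C=CC(C)(C)O2)N1[C@H](Cc2ccccc2)COC1=O | intermediate
25 | (R)-4-benzyl-3-{(2R)-3-[2,4-bis(pivaloyloxy)-3-(3-methylbut-2-en-1-yl)phenyl]-2-[5-(diethylcarbamoyloxy)-2,2-dimethyl-2H-chromen-6-yl]propanoyl}oxazolidin-2-one | O=C([C@@H](c1ccc2c(c1OC(=O)N(CC)CC)C=CC(C)(C)O2)Cc1ccc(OC(=O)C(C)(C)C)c(CC=C(C)C)c1OC(=O)C(C)(C)C)N1[C@H](Cc2ccccc2)COC1=O | intermediate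
26 | 6-{(2R)-1-[2,4-dihydroxy-3-(3-methylbut-2-en-1-yl)phenyl]-3-hydroxypropan-2-yl}-2,2-dimethyl-2H-chromen-5-yl diethylcarbamate | OC[C@@H](c1ccc2c(c1OC(=O)N(CC)CC)C=CC(C)(C)O2)Cc1ccc(O)c(CC=C(C)C)c1O | intermediate
27 | 6-[(3R)-7-hydroxy-8-(3-methylbut-2-en-1-yl)chroman-3-yl]-2,2-dimethyl-2H-chromen-5-yl diethylcarbamate | CC(C)=CCc1c(O)ccc2c1OC[C@@H](c1ccc3c(c1OC(=O)N(CC)CC)C=CC(C)(C)O3)C2 | intermediate
28 | (3R)-3-(5-hydroxy-2,2-dimethyl-2H-chromen-6-yl)-8-(3-methylbut-2-en-1-yl)chroman-7-ol | CC(C)=CCc1c(O)ccc2c1OC[C@@H](c1ccc3c(c1O)C=CC(C)(C)O3)C2 | target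

**Step count and risks**
Total steps: 14. Longest linear sequence: 10 (steps 1 to 6, then 11 to 14); the ring A branch (steps 7 to 10) joins at step 11.

Steps most likely to fail:

Step 3 (proposed new method). What may go wrong: protodesilylation of the aryl–silicon bond by HCl before the annulation, closure at the free ortho carbon instead of the ipso carbon, or telomerisation of the vinyl ether in place of ring closure. Fallback with known chemistry, setting out from 1 and coming back at 11: 1 is protected with MOMCl and i-Pr2NEt as 2-bromo-1,3-bis(methoxymethoxy)benzene F1. Bromine–lithium exchange (n-BuLi, −78 °C) and addition to 3-methylbut-2-enal should give 1-[2,6-bis(methoxymethoxy)phenyl]-3-methylbut-2-en-1-ol F2. HCl in methanol should remove both acetals and close the allylic cation onto oxygen to 2,2-dimethyl-2H-chromen-5-ol F3. NaH and ClCONEt2 then give 11. Here the pyran is built one bond at a time (aryl–C4 first, O1–C2 second), with the position fixed by the bromine.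

Step 2. What may go wrong: sluggish oxidative coupling at the hindered ortho-silyl phenol and copper-promoted loss of the silyl group. Fallback, setting out from 5 and coming back at 7: 5 is acetylated (Ac2O, pyridine, DMAP) to 3-acetoxy-2-(trimethylsilyl)phenyl diethylcarbamate F4. The ester carbonyl is then methylenated with the Tebbe reagent Cp2TiCH2AlClMe2 (THF/toluene, −40 → 0 °C), which should react with the ester and leave the carbamate, to give 7. The C=C bond is made by carbonyl olefination instead of the C–O bond by coupling.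

Step 4. What may go wrong: addition of s-BuLi across the chromene double bond, anionic ortho-Fries migration on warming, or transfer of the carbamoyl group to the new alkoxide. Fallback, setting out from 11 and coming back at 14 (step 5 is then not needed): 12, generated as in step 4, is quenched at once with iodine to give 6-iodo-2,2-dimethyl-2H-chromen-5-yl diethylcarbamate F5. Pd2(dba)3/XPhos-catalysed coupling with the Reformatsky reagent BrZnCH2CO2Et should give ethyl 2-[5-(diethylcarbamoyloxy)-2,2-dimethyl-2H-chromen-6-yl]acetate F6. LiOH in THF/H2O then gives 14.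

**Further compounds**
F1 | step 3 | 2-bromo-1,3-bis(methoxymethoxy)benzene | COCOc1cccc(OCOC)c1Br
F2 | step 3 | 1-[2,6-bis(methoxymethoxy)phenyl]-3-methylbut-2-en-1-ol (racemic) | COCOc1cccc(OCOC)c1C(O)C=C(C)C
F3 | step 3 | 2,2-dimethyl-2H-chromen-5-ol | Oc1cccc2c1C=CC(C)(C)O2
F4 | step 2 | 3-acetoxy-2-(trimethylsilyl)phenyl diethylcarbamate | CC(=O)Oc1cccc(OC(=O)N(CC)CC)c1[Si](C)(C)C
F5 | step 4 | 6-iodo-2,2-dimethyl-2H-chromen-5-yl diethylcarbamate | CCN(CC)C(=O)Oc1c(I)ccc2c1C=CC(C)(C)O2
F6 | step 4 | ethyl 2-[5-(diethylcarbamoyloxy)-2,2-dimethyl-2H-chromen-6-yl]acetate | CCOC(=O)Cc1ccc2c(c1OC(=O)N(CC)CC)C=CC(C)(C)O2
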